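**Strategy.** The ten-membered ring (C1–C10) is made by ring contraction. Its (Z)-C3=C4 bond, conjugated with C5=C6, is the product of a Ramberg–Bäcklund reaction. An eleven-membered thiacycle with sulfur bridging C3 and C4 is closed by double S-alkylation, oxidised, and contracted with loss of SO2; this joins two formerly electrophilic CH2 carbons and creates the diene in one operation. The precursor is a macrocyclic allyl alkyl sulfone bearing the cyclohexene ring (C1, C2, C10, C14 from Evans aldol, dianionic Ireland–Claisen, Krische allylation, RCM) and the silylated C7–C9/C17 array (lactone-enolate aldol, Noyori reduction). The γ-lactone is closed after the contraction, then deprotection and acetylation.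

Key step: step 23

Remark (assumption): compounds 1, 2, 5, 6, 16 and 21 are taken as purchasable (6, 16 and 21 from specialist suppliers).
Locants used in names are those of the target: ten-membered ring C1–C10; cyclohexene C1, C10, C11(=C12), C13, C14; lactone O–C7, C8, C17, C19(=O); C15 = CH3 on C1, C16 = CH2 on C5, C18 = CH3 on C17, C20 = CH3 on C11. "As in the target" means the same spatial arrangement as in the target, which is (1R,2S,7S,8S,9S,10S,14S,17R).

Step 1
Reactants: 1 2-((tert-butyldimethylsilyl)oxy)acetaldehyde; 2 ethyl 2-(triphenyl-λ5-phosphanylidene)propanoate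
Product: 3 ethyl (E)-4-((tert-butyldimethylsilyl)oxy)-2-methylbut-2-enoate
Conditions: CH2Cl2, rt
Reagents that add atoms: none
Why: Wittig olefination with a stabilised ylide should give the (E)-trisubstituted enoate selectively.

Step 2
Reactants: 3 ethyl (E)-4-((tert-butyldimethylsilyl)oxy)-2-methylbut-2-enoate
Product: 4 (E)-4-((tert-butyldimethylsilyl)oxy)-2-methylbut-2-en-1-ol
Conditions: DIBAL-H, CH2Cl2, −78 °C; Rochelle salt
Reagents that add atoms: none
Why: 1,2-reduction of the enoate by DIBAL-H should give the allylic alcohol without touching the silyl ether or the olefin geometry.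

Step 3
Reactants: 5 (R)-4-benzyl-3-propionyloxazolidin-2-one; 6 2-((4-methoxybenzyl)oxy)acetaldehyde
Product: 7 (R)-4-benzyl-3-[(2R,3R)-3-hydroxy-4-((4-methoxybenzyl)oxy)-2-methylbutanoyl]oxazolidin-2-one
Conditions: Bu2BOTf, i-Pr2NEt, CH2Cl2, −78 → 0 °C; then pH 7 buffer, MeOH, H2O2
Reagents that add atoms: none
Why: Evans syn-aldol through the (Z)-boron enolate and a Zimmerman–Traxler chair, in which the (R)-benzyl auxiliary sets the carbinol that becomes C2 (the α-methyl centre is erased in step 5).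

Step 4
Reactants: 7 Evans aldol adduct; 4 (E)-4-((tert-butyldimethylsilyl)oxy)-2-methylbut-2-en-1-ol
Product: 8 (E)-4-((tert-butyldimethylsilyl)oxy)-2-methylbut-2-en-1-yl (2R,3R)-3-hydroxy-4-((4-methoxybenzyl)oxy)-2-methylbutanoate
Conditions: 4, MeMgBr, THF, 0 °C; then 7, 0 °C → rt
Reagents that add atoms: none
Why: Transesterification by the magnesium alkoxide of 4 at the exocyclic imide carbonyl should release the auxiliary and give the allyl ester, low temperature limiting retro-aldol.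

Step 5
Reactants: 8 allyl β-hydroxy ester
Product: 9 (2S,3R)-2-[(2S)-1-((tert-butyldimethylsilyl)oxy)-3-methylbut-3-en-2-yl]-3-hydroxy-4-((4-methoxybenzyl)oxy)-2-methylbutanoic acid
Conditions: LDA (3 equiv), THF, −78 °C → rt; aq. HCl work-up
Reagents that add atoms: none
Why: Dianionic Ireland–Claisen rearrangement, in which the lithium alkoxide–enolate chelate fixes the enolate geometry and directs the allyl unit to the face anti to the C2 oxygen (Fráter–Seebach sense, sets quaternary C1), while the chair transition state with the (E)-olefin places CH2OTBS equatorial and sets C10.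

Step 6
Reactants: 9 carboxylic acid
Product: 10 (2R,3R)-2-[(2S)-1-((tert-butyldimethylsilyl)oxy)-3-methylbut-3-en-2-yl]-4-((4-methoxybenzyl)oxy)-2-methylbutane-1,3-diol
Conditions: LiAlH4, THF, 0 °C → reflux
Reagents that add atoms: none
Why: Hydride reduction of the hindered acid to the primary alcohol (future C14) should leave the silyl and PMB ethers and the alkene intact.

Step 7
Reactants: 10 1,3-diol
Product: 11 (2R,3R,4S)-3-[(2S)-1-((tert-butyldimethylsilyl)oxy)-3-methylbut-3-en-2-yl]-1-((4-methoxybenzyl)oxy)-3-methylhept-6-ene-2,4-diol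
Conditions: [Ir(cod)Cl]2 (2.5 mol%), (S)-Cl,MeO-BIPHEP (5 mol%), Cs2CO3 (20 mol%), 4-chloro-3-nitrobenzoic acid (10 mol%), THF, 100 °C
Reagents that add atoms: allyl acetate, C=CCOC(C)=O
Why: Krische iridium-catalysed transfer-hydrogenative allylation from the alcohol oxidation level, in which only the primary neopentyl alcohol is dehydrogenated and the chiral Ir π-allyl complex sets C14 under catalyst control (2,14-anti diol), the ligand enantiomer being assigned by analogy with bis-allylations of 1,3-diols.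

Step 8
Reactants: 11 diene diol
Product: 12 ring-A diol (cyclohexene with C11=C12)
Conditions: Grubbs II (5 mol%), CH2Cl2, 40 °C
Reagents that add atoms: none
Why: Ring-closing metathesis between the isopropenyl and the terminal vinyl group should close the six-membered ring with the trisubstituted C11=C12 bond and change no stereocentre.

Step 9
Reactants: 12 ring-A diol
Product: 13 tris-TBS ether
Conditions: TBSOTf (3 equiv), 2,6-lutidine, CH2Cl2, 0 °C → rt
Reagents that add atoms: tert-butyldimethylsilyl trifluoromethanesulfonate, CC(C)(C)[Si](C)(C)OS(=O)(=O)C(F)(F)F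
Why: Silylation with the reactive triflate should protect both hindered secondary alcohols (O2, O14).

Step 10
Reactants: 13 tris-TBS ether
Product: 14 primary alcohol (9-OH)
Conditions: CSA (0.2 equiv), MeOH/CH2Cl2, 0 °C
Reagents that add atoms: none
Why: Acid-catalysed methanolysis should cleave the primary TBS ether much faster than the two hindered secondary ones.

Step 11
Reactants: 14 primary alcohol
Product: 15 ring-A aldehyde (C9 = CHO)
Conditions: Dess–Martin periodinane, NaHCO3, CH2Cl2, 0 °C; used at once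
Reagents that add atoms: none
Why: Buffered Dess–Martin oxidation should give the β,γ-unsaturated aldehyde without epimerising C10 or moving the C11=C12 bond.

Step 12
Reactants: 16 (R)-4-methyldihydrofuran-2(3H)-one
Product: 17 (3R,4S)-3-hydroxy-4-methyldihydrofuran-2(3H)-one
Conditions: KHMDS, THF, −78 °C; then the oxaziridine; NH4Cl
Reagents that add atoms: trans-2-(phenylsulfonyl)-3-phenyloxaziridine, O=S(=O)(c1ccccc1)N1OC1c1ccccc1
Why: Davis enolate hydroxylation should occur anti to the C17 methyl; this C8 configuration is provisional and is reset in step 14.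

Step 13
Reactants: 17 hydroxy lactone
Product: 18 (3R,4S)-4-methyl-3-((triethylsilyl)oxy)dihydrofuran-2(3H)-one
Conditions: TESCl, imidazole, DMF, 0 °C → rt
Reagents that add atoms: chlorotriethylsilane, CC[Si](Cl)(CC)CC
Why: Standard silylation should protect the α-hydroxyl so that the lactone can be enolised cleanly.

Step 14
Reactants: 18 α-silyloxy lactone; 15 ring-A aldehyde
Product: 20 aldol adduct (8-OTES, 9-OTBS lactone), via lithium aldolate 19 (not isolated)
Conditions: 18, LDA, THF, −78 °C; add 15; then TBSOTf, 2,6-lutidine, −78 → −20 °C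
Reagents that add atoms: tert-butyldimethylsilyl trifluoromethanesulfonate, CC(C)(C)[Si](C)(C)OS(=O)(=O)C(F)(F)F
Why: Lithium-enolate aldol addition in which the aldehyde enters the tetrasubstituted enolate anti to the adjacent methyl (sets C8, oxygen cis to C18) and a closed Zimmerman–Traxler chair with O–Li cis to O8 gives the 8,9-syn relationship (sets C9), the aldolate being trapped as its TBS ether to block retro-aldol.

Step 15
Reactants: 20 aldol adduct; 21 tert-butyldiphenyl(prop-2-yn-1-yloxy)silane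
Product: 22 hydroxy ynone
Conditions: 21, n-BuLi, THF, −78 °C; then 20, −78 → −20 °C; NH4Cl
Reagents that add atoms: none
Why: Addition of the lithium acetylide to the lactone carbonyl (C7) should stop at the stable lactolate and give the ynone on work-up, forming the C6–C7 bond.

Step 16
Reactants: 22 hydroxy ynone
Product: 23 (7S)-propargylic alcohol (7,19-diol)
Conditions: RuCl(p-cymene)[(R,R)-TsDPEN] (5 mol%), i-PrOH, rt
Reagents that add atoms: none
Why: Noyori asymmetric transfer hydrogenation of the ynone should set C7 under reagent control, the alkyne taking the place of the aryl group in the usual model.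

Step 17
Reactants: 23 propargylic alcohol
Product: 25 (Z)-5-iodo alkene diol, via alkenylaluminate 24 (not isolated)
Conditions: Red-Al, THF, 0 °C → rt; then I2, −78 → 0 °C
Reagents that add atoms: iodine, II
Why: Alkoxide-directed trans-hydroalumination of the propargylic alcohol places aluminium on the distal carbon C5, and iodinolysis with retention should fix the C5=C6 geometry (iodine, later C4, cis to C7).

Step 18
Reactants: 25 iodo diol
Product: 26 7,19-bis-TES ether
Conditions: TESOTf, 2,6-lutidine, CH2Cl2, −78 → 0 °C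
Reagents that add atoms: triethylsilyl trifluoromethanesulfonate, CC[Si](CC)(CC)OS(=O)(=O)C(F)(F)F
Why: Silylation should mask O7 and O19 so that only O3 and O4 are activated later and no alkoxide or carboxylate leaving group sits at C7 during the contraction.

Step 19
Reactants: 26 bis-TES ether
Product: 27 C3 primary alcohol
Conditions: DDQ, CH2Cl2/pH 7 buffer, 0 °C
Reagents that add atoms: none
Why: Oxidative cleavage of the PMB ether by DDQ should free O3 without affecting silyl ethers or the vinyl iodide.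

Step 20
Reactants: 27 iodo alcohol
Product: 28 3,4-diol
Conditions: Pd(PPh3)4 (10 mol%), toluene, 90 °C
Reagents that add atoms: (tributylstannyl)methanol, CCCC[Sn](CCCC)(CCCC)CO
Why: Stille coupling should replace iodine by CH2OH (C4) with retention of the olefin geometry.

Step 21
Reactants: 28 3,4-diol
Product: 30 eleven-membered cyclic sulfide, via bis-mesylate 29 (not isolated)
Conditions: Ms2O, i-Pr2NEt, CH2Cl2, −20 °C; then Na2S·9H2O, DMF, 2 mM, rt
Reagents that add atoms: sodium sulfide, [Na+].[Na+].[S-2]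
Why: Double S-alkylation, in which sulfide displaces the allylic mesylate first and the resulting thiolate closes the ring at the primary C3 mesylate (11-exo-tet) under high dilution.

Step 22
Reactants: 30 cyclic sulfide
Product: 31 cyclic sulfone
Conditions: TPAP (10 mol%), NMO, 4 Å MS, MeCN, rt
Reagents that add atoms: N-methylmorpholine N-oxide, C[N+]1([O-])CCOCC1
Why: Perruthenate-catalysed S-oxidation should take the sulfide to the sulfone without epoxidising either alkene or cleaving silyl ethers.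

Step 23
Reactants: 31 eleven-membered cyclic sulfone
Product: 34 ten-membered (3Z)-3,5-diene, via α-bromo sulfone 32 (not isolated), via episulfone 33 (not isolated)
Conditions: KOH/Al2O3, CBr2F2, t-BuOH/CH2Cl2, 5 °C → rt
Reagents that add atoms: none
Why: Ramberg–Bäcklund ring contraction under Meyers–Chan conditions: base removes an allylic α-proton at C4, the carbanion is brominated by CBr2F2, a second deprotonation at C3 closes the episulfone by 1,3-displacement of bromide (3-exo-tet), and cheletropic loss of SO2 leaves the C3=C4 bond, so the eleven-membered thiacycle becomes the ten-membered carbocycle. The closest known reaction type is the Ramberg–Bäcklund contraction of cyclic allyl and benzyl sulfones to cyclic dienes and cyclophanes. No stereocentre is formed, and the Z geometry at C3=C4 is expected because a cis-fused episulfone is the kinetic closure product and an E,Z-1,3-diene would be badly strained in the fused ten-membered ring. Either α-carbon may carry the bromine, since both α-bromo sulfones collapse to the same alkene. The step needs the C3 carbanion not to expel O2 and the C4 allyl anion not to expel O7 (1,4-elimination); both oxygens are silyl ethers, which are poor leaving groups, and no lactone, ester or free alkoxide is present.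

Step 24
Reactants: 34 ring-contracted diene
Product: 35 7,19-diol
Conditions: HF·pyridine, pyridine, THF, 0 °C
Reagents that add atoms: none
Why: Buffered fluoride desilylation should remove the primary (O19) and the allylic secondary (O7) TES ethers well before the tertiary TES, the hindered TBS and the TBDPS ethers.

Step 25
Reactants: 35 7,19-diol
Product: 36 γ-lactone (O7–C19=O), silyl-protected
Conditions: TEMPO (20 mol%), PhI(OAc)2, CH2Cl2, rt
Reagents that add atoms: none
Why: TEMPO/PhI(OAc)2 oxidative lactonisation: the primary C19 alcohol is oxidised first, O7 closes the five-membered lactol, and this is oxidised to the lactone, while silylated O9 cannot form the isomeric lactone and the neutral medium should spare C17.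

Step 26
Reactants: 36 protected lactone
Product: 37 pentaol lactone (2,8,9,14,16-OH)
Conditions: HF·pyridine (excess), THF, 0 → 40 °C
Reagents that add atoms: none
Why: Global fluoride desilylation under mildly acidic conditions should free all five hydroxyls without opening or migrating the lactone.

Step 27
Reactants: 37 pentaol lactone
Product: 38 target, CNP0224753.2
Conditions: Ac2O, pyridine, DMAP (cat.), CH2Cl2, 0 °C → rt
Reagents that add atoms: acetic anhydride, CC(=O)OC(C)=O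
Why: DMAP-catalysed acetylation should esterify the primary (O16) and the three secondary hydroxyls (O2, O9, O14) and leave the hindered tertiary 8-OH free.

**Compound list**

1 | 2-((tert-butyldimethylsilyl)oxy)acetaldehyde | O=CCO[Si](C)(C)C(C)(C)C | starting material
2 | ethyl 2-(triphenyl-λ5-phosphanylidene)propanoate | CCOC(=O)C(C)=P(c1ccccc1)(c1ccccc1)c1ccccc1 | starting material
3 | ethyl (E)-4-((tert-butyldimethylsilyl)oxy)-2-methylbut-2-enoate | CCOC(=O)/C(C)=C/CO[Si](C)(C)C(C)(C)C | intermediate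
4 | (E)-4-((tert-butyldimethylsilyl)oxy)-2-methylbut-2-en-1-ol | OC/C(C)=C/CO[Si](C)(C)C(C)(C)C | intermediate
5 | (R)-4-benzyl-3-propionyloxazolidin-2-one | CCC(=O)N1[C@H](Cc2ccccc2)COC1=O | starting material
6 | 2-((4-methoxybenzyl)oxy)acetaldehyde | O=CCOCc1ccc(OC)cc1 | starting material
7 | (R)-4-benzyl-3-[(2R,3R)-3-hydroxy-4-((4-methoxybenzyl)oxy)-2-methylbutanoyl]oxazolidin-2-one | O=C1OC[C@@H](Cc2ccccc2)N1C(=O)[C@H](C)[C@@H](O)COCc1ccc(OC)cc1 | intermediate
8 | (E)-4-((tert-butyldimethylsilyl)oxy)-2-methylbut-2-en-1-yl (2R,3R)-3-hydroxy-4-((4-methoxybenzyl)oxy)-2-methylbutanoate | CC(C)(C)[Si](C)(C)OC/C=C(\C)COC(=O)[C@H](C)[C@@H](O)COCc1ccc(OC)cc1 | intermediate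
9 | (2S,3R)-2-[(2S)-1-((tert-butyldimethylsilyl)oxy)-3-methylbut-3-en-2-yl]-3-hydroxy-4-((4-methoxybenzyl)oxy)-2-methylbutanoic acid (C1, C2, C10 as in the target) | OC(=O)[C@](C)([C@@H](O)COCc1ccc(OC)cc1)[C@@H](CO[Si](C)(C)C(C)(C)C)C(C)=C | intermediate
10 | (2R,3R)-2-[(2S)-1-((tert-butyldimethylsilyl)oxy)-3-methylbut-3-en-2-yl]-4-((4-methoxybenzyl)oxy)-2-methylbutane-1,3-diol | OC[C@](C)([C@@H](O)COCc1ccc(OC)cc1)[C@@H](CO[Si](C)(C)C(C)(C)C)C(C)=C | intermediate
11 | (2R,3R,4S)-3-[(2S)-1-((tert-butyldimethylsilyl)oxy)-3-methylbut-3-en-2-yl]-1-((4-methoxybenzyl)oxy)-3-methylhept-6-ene-2,4-diol (C1, C2, C10, C14 as in the target) | C=CC[C@H](O)[C@](C)([C@@H](O)COCc1ccc(OC)cc1)[C@@H](CO[Si](C)(C)C(C)(C)C)C(C)=C | intermediate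
12 | ring-A diol: 5-(((tert-butyldimethylsilyl)oxy)methyl)-6-[(1R)-1-hydroxy-2-((4-methoxybenzyl)oxy)ethyl]-4,6-dimethylcyclohex-3-en-1-ol, C1/C2/C10/C14 as in the target | CC1=CC[C@H](O)[C@](C)([C@@H](O)COCc2ccc(OC)cc2)[C@H]1CO[Si](C)(C)C(C)(C)C | intermediate
13 | tris-TBS ether of 12 (O2, O14 and O9 silylated, O3 as PMB ether) | CC1=CC[C@H](O[Si](C)(C)C(C)(C)C)[C@](C)([C@@H](O[Si](C)(C)C(C)(C)C)COCc2ccc(OC)cc2)[C@H]1CO[Si](C)(C)C(C)(C)C | intermediate
14 | primary alcohol: [5-((tert-butyldimethylsilyl)oxy)-6-[(1R)-1-((tert-butyldimethylsilyl)oxy)-2-((4-methoxybenzyl)oxy)ethyl]-2,6-dimethylcyclohex-2-en-1-yl]methanol, stereocentres as in the target | CC1=CC[C@H](O[Si](C)(C)C(C)(C)C)[C@](C)([C@@H](O[Si](C)(C)C(C)(C)C)COCc2ccc(OC)cc2)[C@H]1CO | intermediate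
15 | ring-A aldehyde: 5-((tert-butyldimethylsilyl)oxy)-6-[(1R)-1-((tert-butyldimethylsilyl)oxy)-2-((4-methoxybenzyl)oxy)ethyl]-2,6-dimethylcyclohex-2-ene-1-carbaldehyde, stereocentres as in the target | CC1=CC[C@H](O[Si](C)(C)C(C)(C)C)[C@](C)([C@@H](O[Si](C)(C)C(C)(C)C)COCc2ccc(OC)cc2)[C@H]1C=O | intermediate
16 | (R)-4-methyldihydrofuran-2(3H)-one | C[C@H]1COC(=O)C1 | starting material
17 | (3R,4S)-3-hydroxy-4-methyldihydrofuran-2(3H)-one (trans) | C[C@H]1COC(=O)[C@@H]1O | intermediate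
18 | (3R,4S)-4-methyl-3-((triethylsilyl)oxy)dihydrofuran-2(3H)-one | C[C@H]1COC(=O)[C@@H]1O[Si](CC)(CC)CC | intermediate
19 | lithium aldolate: 9-O-lithium alkoxide of the adduct of 18 and 15 (C8, C9 as in the target) | CC1=CC[C@H](O[Si](C)(C)C(C)(C)C)[C@](C)([C@@H](O[Si](C)(C)C(C)(C)C)COCc2ccc(OC)cc2)[C@H]1[C@H]([O-])[C@@]2(O[Si](CC)(CC)CC)C(=O)OC[C@@H]2C.[Li+] | intermediate (not isolated)
20 | aldol adduct: (4S)-4-methyl-3-((triethylsilyl)oxy)-3-[(tert-butyldimethylsilyl)oxy(ring-A)methyl]dihydrofuran-2(3H)-one; lactone C=O is C7, OCH2 is C19; C8 (OTES cis to C18) and C9 as in the target | CC1=CC[C@H](O[Si](C)(C)C(C)(C)C)[C@](C)([C@@H](O[Si](C)(C)C(C)(C)C)COCc2ccc(OC)cc2)[C@H]1[C@H](O[Si](C)(C)C(C)(C)C)[C@@]2(O[Si](CC)(CC)CC)C(=O)OC[C@@H]2C | intermediate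
21 | tert-butyldiphenyl(prop-2-yn-1-yloxy)silane | C#CCO[Si](c1ccccc1)(c1ccccc1)C(C)(C)C | starting material
22 | hydroxy ynone: C7 ketone conjugated to C6≡C5–C16H2OTBDPS, free C19H2OH, 8-OTES, 9-OTBS (in equilibrium with its five-membered hemiketal) | CC1=CC[C@H](O[Si](C)(C)C(C)(C)C)[C@](C)([C@@H](O[Si](C)(C)C(C)(C)C)COCc2ccc(OC)cc2)[C@H]1[C@H](O[Si](C)(C)C(C)(C)C)[C@](O[Si](CC)(CC)CC)([C@@H](C)CO)C(=O)C#CCO[Si](c2ccccc2)(c2ccccc2)C(C)(C)C | intermediate
23 | (7S)-propargylic alcohol, 7,19-diol (C7 as in the target) | CC1=CC[C@H](O[Si](C)(C)C(C)(C)C)[C@](C)([C@@H](O[Si](C)(C)C(C)(C)C)COCc2ccc(OC)cc2)[C@H]1[C@H](O[Si](C)(C)C(C)(C)C)[C@](O[Si](CC)(CC)CC)([C@@H](C)CO)[C@@H](O)C#CCO[Si](c2ccccc2)(c2ccccc2)C(C)(C)C | intermediate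
24 | sodium alkenylaluminate: five-membered O7–Al–C5 chelate, H on C6 trans to Al, 19-alkoxide | CC1=CC[C@H](O[Si](C)(C)C(C)(C)C)[C@](C)([C@@H](O[Si](C)(C)C(C)(C)C)COCc2ccc(OC)cc2)[C@H]1[C@H](O[Si](C)(C)C(C)(C)C)[C@](O[Si](CC)(CC)CC)([C@@H](C)C[O-])[C@H]3O[Al-](OCCOC)(OCCOC)C(CO[Si](c2ccccc2)(c2ccccc2)C(C)(C)C)=C3.[Na+].[Na+] | intermediate (not isolated)
25 | (Z)-5-iodo alkene 7,19-diol (I on C5 cis to C7) | CC1=CC[C@H](O[Si](C)(C)C(C)(C)C)[C@](C)([C@@H](O[Si](C)(C)C(C)(C)C)COCc2ccc(OC)cc2)[C@H]1[C@H](O[Si](C)(C)C(C)(C)C)[C@](O[Si](CC)(CC)CC)([C@@H](C)CO)[C@@H](O)/C=C(\I)CO[Si](c2ccccc2)(c2ccccc2)C(C)(C)C | intermediate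
26 | 7,19-bis-O-TES ether of 25 | CC1=CC[C@H](O[Si](C)(C)C(C)(C)C)[C@](C)([C@@H](O[Si](C)(C)C(C)(C)C)COCc2ccc(OC)cc2)[C@H]1[C@H](O[Si](C)(C)C(C)(C)C)[C@](O[Si](CC)(CC)CC)([C@@H](C)CO[Si](CC)(CC)CC)[C@@H](O[Si](CC)(CC)CC)/C=C(\I)CO[Si](c2ccccc2)(c2ccccc2)C(C)(C)C | intermediate
27 | C3 primary alcohol (PMB removed), vinyl iodide | CC1=CC[C@H](O[Si](C)(C)C(C)(C)C)[C@](C)([C@@H](O[Si](C)(C)C(C)(C)C)CO)[C@H]1[C@H](O[Si](C)(C)C(C)(C)C)[C@](O[Si](CC)(CC)CC)([C@@H](C)CO[Si](CC)(CC)CC)[C@@H](O[Si](CC)(CC)CC)/C=C(\I)CO[Si](c2ccccc2)(c2ccccc2)C(C)(C)C | intermediate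
28 | 3,4-diol (C4H2OH on C5, cis to C7) | CC1=CC[C@H](O[Si](C)(C)C(C)(C)C)[C@](C)([C@@H](O[Si](C)(C)C(C)(C)C)CO)[C@H]1[C@H](O[Si](C)(C)C(C)(C)C)[C@](O[Si](CC)(CC)CC)([C@@H](C)CO[Si](CC)(CC)CC)[C@@H](O[Si](CC)(CC)CC)/C=C(\CO)CO[Si](c2ccccc2)(c2ccccc2)C(C)(C)C | intermediate
29 | 3,4-bis(methanesulfonate) of 28 | CC1=CC[C@H](O[Si](C)(C)C(C)(C)C)[C@](C)([C@@H](O[Si](C)(C)C(C)(C)C)COS(C)(=O)=O)[C@H]1[C@H](O[Si](C)(C)C(C)(C)C)[C@](O[Si](CC)(CC)CC)([C@@H](C)CO[Si](CC)(CC)CC)[C@@H](O[Si](CC)(CC)CC)/C=C(\COS(C)(=O)=O)CO[Si](c2ccccc2)(c2ccccc2)C(C)(C)C | intermediate (not isolated)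
30 | eleven-membered cyclic sulfide: S bridges C3 and C4; ring S–C4–C5=C6–C7–C8–C9–C10–C1–C2–C3; 2,9,14-tri-O-TBS, 7,8,19-tri-O-TES, 16-O-TBDPS; stereocentres as in the target | CC(C)(C)[Si](c1ccccc1)(c1ccccc1)OCC1=C/[C@H](O[Si](CC)(CC)CC)[C@@](O[Si](CC)(CC)CC)([C@@H](C)CO[Si](CC)(CC)CC)[C@@H](O[Si](C)(C)C(C)(C)C)[C@H]2C(C)=CC[C@H](O[Si](C)(C)C(C)(C)C)[C@]2(C)[C@@H](O[Si](C)(C)C(C)(C)C)CSC\1 | intermediate
31 | eleven-membered cyclic sulfone (S,S-dioxide of 30) | CC(C)(C)[Si](c1ccccc1)(c1ccccc1)OCC1=C/[C@H](O[Si](CC)(CC)CC)[C@@](O[Si](CC)(CC)CC)([C@@H](C)CO[Si](CC)(CC)CC)[C@@H](O[Si](C)(C)C(C)(C)C)[C@H]2C(C)=CC[C@H](O[Si](C)(C)C(C)(C)C)[C@]2(C)[C@@H](O[Si](C)(C)C(C)(C)C)CS(=O)(=O)C\1 | intermediate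
32 | α-bromo sulfone (Br on C4, either configuration) | CC(C)(C)[Si](c1ccccc1)(c1ccccc1)OCC1=C/[C@H](O[Si](CC)(CC)CC)[C@@](O[Si](CC)(CC)CC)([C@@H](C)CO[Si](CC)(CC)CC)[C@@H](O[Si](C)(C)C(C)(C)C)[C@H]2C(C)=CC[C@H](O[Si](C)(C)C(C)(C)C)[C@]2(C)[C@@H](O[Si](C)(C)C(C)(C)C)CS(=O)(=O)C\1Br | intermediate (not isolated)
33 | episulfone (thiirane 1,1-dioxide across C3–C4, fused to the ten-membered ring) | CC(C)(C)[Si](c1ccccc1)(c1ccccc1)OCC1=C/[C@H](O[Si](CC)(CC)CC)[C@@](O[Si](CC)(CC)CC)([C@@H](C)CO[Si](CC)(CC)CC)[C@@H](O[Si](C)(C)C(C)(C)C)[C@H]2C(C)=CC[C@H](O[Si](C)(C)C(C)(C)C)[C@]2(C)[C@@H](O[Si](C)(C)C(C)(C)C)C3C\1S3(=O)=O | intermediate (not isolated)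
34 | ten-membered (3Z)-3,5-diene: 2,9,14-tri-O-TBS, 7,8,19-tri-O-TES, 16-O-TBDPS seco-lactone; stereocentres as in the target | CC(C)(C)[Si](c1ccccc1)(c1ccccc1)OCC1=C/[C@H](O[Si](CC)(CC)CC)[C@@](O[Si](CC)(CC)CC)([C@@H](C)CO[Si](CC)(CC)CC)[C@@H](O[Si](C)(C)C(C)(C)C)[C@H]2C(C)=CC[C@H](O[Si](C)(C)C(C)(C)C)[C@]2(C)[C@@H](O[Si](C)(C)C(C)(C)C)/C=C\1 | intermediate
35 | 7,19-diol of 34 (8-OTES retained) | CC(C)(C)[Si](c1ccccc1)(c1ccccc1)OCC1=C/[C@H](O)[C@@](O[Si](CC)(CC)CC)([C@@H](C)CO)[C@@H](O[Si](C)(C)C(C)(C)C)[C@H]2C(C)=CC[C@H](O[Si](C)(C)C(C)(C)C)[C@]2(C)[C@@H](O[Si](C)(C)C(C)(C)C)/C=C\1 | intermediate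
36 | protected γ-lactone (O7–C19=O): 2,9,14-tri-O-TBS, 8-O-TES, 16-O-TBDPS; all stereocentres as in the target | CC(C)(C)[Si](c1ccccc1)(c1ccccc1)OCC1=C/[C@@H]2OC(=O)[C@H](C)[C@@]2(O[Si](CC)(CC)CC)[C@@H](O[Si](C)(C)C(C)(C)C)[C@H]2C(C)=CC[C@H](O[Si](C)(C)C(C)(C)C)[C@]2(C)[C@@H](O[Si](C)(C)C(C)(C)C)/C=C\1 | intermediate
37 | pentaol lactone (2,8,9,14,16-pentahydroxy; the target without its four acetyl groups) | OCC1=C/[C@@H]2OC(=O)[C@H](C)[C@@]2(O)[C@@H](O)[C@H]2C(C)=CC[C@H](O)[C@]2(C)[C@@H](O)/C=C\1 | intermediate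
38 | CNP0224753.2: (1R,2S,7S,8S,9S,10S,14S,17R)-2,9,14,16-tetraacetoxy-8-hydroxy-briara-3(Z),5,11-trien-19,7-olide | CC(=O)OCC1=C/[C@@H]2OC(=O)[C@H](C)[C@@]2(O)[C@@H](OC(C)=O)[C@H]2C(C)=CC[C@H](OC(C)=O)[C@]2(C)[C@@H](OC(C)=O)/C=C\1 | target

**Totals.** Total step count: 27. Longest linear sequence: 24 steps (steps 1, 2, 4–11, 14–27).

**Steps most likely to fail**

1. Step 23 (ring contraction). The α-bromination may run on to the dibromide at the allylic carbon, or the allyl anion may be brominated at C6. A silyloxy group may also be expelled (1,2- from C3 or 1,4- from C4) before the episulfone closes, and the new olefin may form partly as the E isomer. Fallback: it sets out from sulfone 31 and returns at diene 34. The sulfone is deprotonated once at the allylic carbon with LiHMDS (1.05 equiv, THF, −78 °C) and quenched with hexachloroethane, to give the isolated α-chloro sulfone F1. This is then treated with KOt-Bu in THF (−78 → 0 °C) in a separate, base-only Ramberg–Bäcklund step. Halogenation is thus stoichiometric and finished before any excess base, hydroxide or halogen source meets the substrate.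

2. Step 14 (aldol union). The basic enolate may enolise the β,γ-unsaturated aldehyde, causing C10 epimerisation or olefin migration. Addition between two hindered partners may stall or revert, and the aldehyde's own facial preference may oppose the chair transition state at C9. Fallback: it sets out from lactone 18 (with aldehyde 15) and returns at 20. The lactone is converted (LDA, TMSCl) into the trimethylsilyl ketene acetal F2, which is added to 15 under BF3·OEt2 (non-basic Mukaiyama aldol, attack anti to the methyl) to give the aldol adduct F3 as C9 epimers. Dess–Martin oxidation gives the C9 ketone F4, and Felkin–Anh reduction (L-Selectride, −78 °C, hydride anti to the quaternary C1) gives the 9S alcohol F5. Silylation with TBSOTf/2,6-lutidine then gives 20.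

3. Step 21 (macrocyclisation). Intermolecular sulfide formation may outrun ring closure and give oligomers. Closure at the β-branched C3 mesylate may be slow enough for the allylic mesylate to decompose or for thiolate to be lost by oxidation. Fallback: it sets out from alcohol 27 and returns at sulfide 30. Mitsunobu reaction (PPh3, DIAD, AcSH) installs sulfur at the hindered C3 first, giving the thioacetate iodide F6. Stille hydroxymethylation gives the allylic alcohol thioacetate F7, and CBr4/PPh3 gives the allylic bromide thioacetate F8. Degassed K2CO3/MeOH at high dilution then frees the thiolate, which closes the ring on the fast allylic position to give 30.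

**Further compounds**

F1 | step 23 | α-chloro sulfone (Cl on C4 of 31) | CC(C)(C)[Si](c1ccccc1)(c1ccccc1)OCC1=C/[C@H](O[Si](CC)(CC)CC)[C@@](O[Si](CC)(CC)CC)([C@@H](C)CO[Si](CC)(CC)CC)[C@@H](O[Si](C)(C)C(C)(C)C)[C@H]2C(C)=CC[C@H](O[Si](C)(C)C(C)(C)C)[C@]2(C)[C@@H](O[Si](C)(C)C(C)(C)C)CS(=O)(=O)C\1Cl
F2 | step 14 | trimethylsilyl ketene acetal of 18: (S)-triethyl((4-methyl-2-((trimethylsilyl)oxy)-4,5-dihydrofuran-3-yl)oxy)silane | C[C@H]1COC(O[Si](C)(C)C)=C1O[Si](CC)(CC)CC
F3 | step 14 | aldol adduct with free 9-OH, C9 epimers (C8 as in the target) | CC1=CC[C@H](O[Si](C)(C)C(C)(C)C)[C@](C)([C@@H](O[Si](C)(C)C(C)(C)C)COCc2ccc(OC)cc2)[C@H]1C(O)[C@@]2(O[Si](CC)(CC)CC)C(=O)OC[C@@H]2C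
F4 | step 14 | C9 ketone | CC1=CC[C@H](O[Si](C)(C)C(C)(C)C)[C@](C)([C@@H](O[Si](C)(C)C(C)(C)C)COCc2ccc(OC)cc2)[C@H]1C(=O)[C@@]2(O[Si](CC)(CC)CC)C(=O)OC[C@@H]2C
F5 | step 14 | 9S alcohol (C9 as in the target; neutral form of 19) | CC1=CC[C@H](O[Si](C)(C)C(C)(C)C)[C@](C)([C@@H](O[Si](C)(C)C(C)(C)C)COCc2ccc(OC)cc2)[C@H]1[C@H](O)[C@@]2(O[Si](CC)(CC)CC)C(=O)OC[C@@H]2C
F6 | step 21 | C3 thioacetate, vinyl iodide | CC1=CC[C@H](O[Si](C)(C)C(C)(C)C)[C@](C)([C@@H](O[Si](C)(C)C(C)(C)C)CSC(C)=O)[C@H]1[C@H](O[Si](C)(C)C(C)(C)C)[C@](O[Si](CC)(CC)CC)([C@@H](C)CO[Si](CC)(CC)CC)[C@@H](O[Si](CC)(CC)CC)/C=C(\I)CO[Si](c2ccccc2)(c2ccccc2)C(C)(C)C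
F7 | step 21 | C3 thioacetate, C4 allylic alcohol | CC1=CC[C@H](O[Si](C)(C)C(C)(C)C)[C@](C)([C@@H](O[Si](C)(C)C(C)(C)C)CSC(C)=O)[C@H]1[C@H](O[Si](C)(C)C(C)(C)C)[C@](O[Si](CC)(CC)CC)([C@@H](C)CO[Si](CC)(CC)CC)[C@@H](O[Si](CC)(CC)CC)/C=C(\CO)CO[Si](c2ccccc2)(c2ccccc2)C(C)(C)C
F8 | step 21 | C3 thioacetate, C4 allylic bromide | CC1=CC[C@H](O[Si](C)(C)C(C)(C)C)[C@](C)([C@@H](O[Si](C)(C)C(C)(C)C)CSC(C)=O)[C@H]1[C@H](O[Si](C)(C)C(C)(C)C)[C@](O[Si](CC)(CC)CC)([C@@H](C)CO[Si](CC)(CC)CC)[C@@H](O[Si](CC)(CC)CC)/C=C(\CBr)CO[Si](c2ccccc2)(c2ccccc2)C(C)(C)C
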